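**Strategy.** The butenolide (ring A: O1, C2=O, C3H=C4, C5H2) is read as a terminal alkyne, C3≡C4, that has taken up CO2 at C3 and a hydroxymethyl anion equivalent at C4 on the same face. A nickel-mediated three-component coupling of the fully elaborated, bis-silylated sesterterpenoid alkyne with CO2 and (pivaloyloxy)methylzinc iodide therefore makes the C2–C3 and C4–C5 bonds in one operation; pivalate cleavage then closes the lactone. The alkyne precursor is assembled from an (R)-propargylic alcohol (Brown allylation of an ynal), a (Z)-α-iodoenoate olefination and a B-alkyl Suzuki coupling with a farnesal-derived homofarnesyl borane.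

Key step: step 11

Remark: the carbinol centre is R in the target and keeps this descriptor in every intermediate, because the alkynyl or butenolide carbon always outranks the CH2 neighbour; TBS = tert-butyldimethylsilyl.

**Step 1**
Reactants: 1 3-(trimethylsilyl)prop-2-ynal
Product: 2 (3R)-1-(trimethylsilyl)hex-5-en-1-yn-3-ol
Conditions: (+)-Ipc2B(allyl), Et2O, −78 °C; then 3 M NaOH, 30% H2O2, 0 °C
Reagents that add atoms: (+)-B-allyldiisopinocampheylborane (the reagent derived from (−)-α-pinene), C=CCB([C@H]1C[C@H]2C[C@H](C2(C)C)[C@@H]1C)[C@H]1C[C@H]2C[C@H](C2(C)C)[C@@H]1C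
Why: Brown asymmetric allylboration through a closed chair (Zimmerman–Traxler) transition state; the (−)-α-pinene-derived reagent should deliver allyl to the Re face of the ynal and so set the R carbinol centre.

**Step 2**
Reactants: 2 (3R)-1-(trimethylsilyl)hex-5-en-1-yn-3-ol
Product: 3 (3R)-3-(TBS-oxy)-1-(trimethylsilyl)hex-5-en-1-yne
Conditions: TBSCl, imidazole, DMF, rt
Reagents that add atoms: tert-butyldimethylsilyl chloride, CC(C)(C)[Si](C)(C)Cl
Why: standard O-silylation of a secondary propargylic alcohol; the stereocentre is not involved.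

**Step 3**
Reactants: 3 (3R)-3-(TBS-oxy)-1-(trimethylsilyl)hex-5-en-1-yne
Product: 4 (3R)-3-(TBS-oxy)-5-(trimethylsilyl)pent-4-ynal
Conditions: O3, CH2Cl2, −78 °C (Sudan red end point); then PPh3, −78 °C to rt
Reagents that add atoms: ozone, [O-][O+]=O
Why: ozonolysis with reductive work-up; the terminal alkene should react far faster than the silyl-capped alkyne, and titration to the indicator end point limits over-oxidation.

**Step 4**
Reactants: 4 (3R)-3-(TBS-oxy)-5-(trimethylsilyl)pent-4-ynal
Product: 5 ethyl (2Z,5R)-5-(TBS-oxy)-2-iodo-7-(trimethylsilyl)hept-2-en-6-ynoate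
Conditions: Ph3P=CHCO2Et, N-iodosuccinimide, K2CO3, CH2Cl2, −20 °C; then 4, −20 °C to rt
Reagents that add atoms: ethyl (triphenylphosphoranylidene)acetate, CCOC(=O)C=P(c1ccccc1)(c1ccccc1)c1ccccc1; N-iodosuccinimide, O=C1CCC(=O)N1I
Why: Wittig olefination with the iodo-substituted stabilized ylide formed in the flask; stabilized ylides place the ester trans to the aldehyde-derived chain, which is the Z iodoalkene by the CIP rules.

**Step 5**
Reactants: 5 ethyl (2Z,5R)-5-(TBS-oxy)-2-iodo-7-(trimethylsilyl)hept-2-en-6-ynoate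
Product: 6 (2Z,5R)-5-(TBS-oxy)-2-iodo-7-(trimethylsilyl)hept-2-en-6-yn-1-ol
Conditions: (i-Bu)2AlH (2.2 equiv), CH2Cl2, −78 °C; aq. potassium sodium tartrate
Reagents that add atoms: none
Why: 1,2-reduction of the enoate to the allylic alcohol by diisobutylaluminium hydride; vinyl iodide, silyl ether and silyl alkyne are inert at −78 °C.

**Step 6**
Reactants: 6 (2Z,5R)-5-(TBS-oxy)-2-iodo-7-(trimethylsilyl)hept-2-en-6-yn-1-ol
Product: 7 (2Z,5R)-1,5-bis(TBS-oxy)-2-iodo-7-(trimethylsilyl)hept-2-en-6-yne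
Conditions: TBSCl, imidazole, DMF, rt
Reagents that add atoms: tert-butyldimethylsilyl chloride, CC(C)(C)[Si](C)(C)Cl
Why: standard silylation of the primary allylic alcohol, which must be masked for the organozinc and nickel chemistry later.

**Step 7**
Reactants: 8 (2E,6E)-farnesol
Product: 9 (2E,6E)-farnesal
Conditions: TEMPO (10 mol %), PhI(OAc)2, CH2Cl2, rt
Reagents that add atoms: none
Why: oxoammonium-mediated oxidation of a primary allylic alcohol, which should stop at the enal and keep the 2E geometry.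

**Step 8**
Reactants: 9 (2E,6E)-farnesal
Product: 10 (3E,7E)-4,8,12-trimethyltrideca-1,3,7,11-tetraene
Conditions: Ph3PCH3Br, KOt-Bu, THF, 0 °C; then 9, 0 °C to rt
Reagents that add atoms: methyltriphenylphosphonium bromide, C[P+](c1ccccc1)(c1ccccc1)c1ccccc1.[Br-]
Why: Wittig methylenation of the enal at the carbonyl carbon gives the terminal 1,3-diene without touching the trisubstituted alkenes.

**Step 9**
Reactants: 10 (3E,7E)-4,8,12-trimethyltrideca-1,3,7,11-tetraene; 7 (2Z,5R)-1,5-bis(TBS-oxy)-2-iodo-7-(trimethylsilyl)hept-2-en-6-yne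
Product: 12 (3R,5E,9E,13E)-3-(TBS-oxy)-6-[(TBS-oxy)methyl]-10,14,18-trimethyl-1-(trimethylsilyl)nonadeca-5,9,13,17-tetraen-1-yne, via B-homofarnesyl-9-BBN 11 (not isolated)
Conditions: 10, 9-BBN-H dimer, THF, 0 °C to rt; then 7, [1,1'-bis(diphenylphosphino)ferrocene]palladium dichloride (5 mol %), AsPh3, 3 M aq. K3PO4, DMF, rt
Reagents that add atoms: none
Why: 9-BBN should hydroborate only the terminal vinyl carbon of the diene, and the B-alkyl Suzuki–Miyaura coupling joins the homofarnesyl group to the vinyl iodide with retention of alkene geometry, so the chain ends up cis to the carbinol-bearing CH2.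

**Step 10**
Reactants: 12 the C-silylated enyne from step 9
Product: 13 (3R,5E,9E,13E)-3-(TBS-oxy)-6-[(TBS-oxy)methyl]-10,14,18-trimethylnonadeca-5,9,13,17-tetraen-1-yne
Conditions: K2CO3 (0.5 equiv), MeOH/THF, rt
Reagents that add atoms: none
Why: methoxide-induced protodesilylation of the alkynyl silane; the TBS ethers are stable to these conditions.

**Step 11**
Reactants: 13 the terminal alkyne from step 10
Product: 15 (2E,4R,6E,10E,14E)-4-(TBS-oxy)-7-[(TBS-oxy)methyl]-11,15,19-trimethyl-3-[(pivaloyloxy)methyl]icosa-2,6,10,14,18-pentaenoic acid, via oxanickelacyclopentenone 14 (not isolated)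
Conditions: bis(cycloocta-1,5-diene)nickel, Ni(C8H12)2 (1.1 equiv), DBU (2.5 equiv), CO2 (1 atm), THF, 0 °C, slow addition of 13; then PivOCH2ZnI (3 equiv; from PivOCH2I and zinc dust, THF, 10 °C), 0 °C to rt; cold 0.5 M HCl
Reagents that add atoms: carbon dioxide, O=C=O; iodomethyl pivalate, CC(C)(C)C(=O)OCI
Why: Zerovalent nickel should couple the terminal alkyne with CO2 by oxidative cyclization to the five-membered oxanickelacyclopentenone 14, with the carboxyl carbon on the unsubstituted alkyne carbon (new C2–C3 bond) and nickel on the substituted one; transmetalation of the Ni–O bond with the (pivaloyloxy)methylzinc iodide and C(sp2)–C(sp3) reductive elimination then form the C4–C5 bond with retention, so CO2H and CH2OPiv end up cis (net syn carbo-carboxylation). The closest known reaction type is the nickel-mediated alkylative carboxylation of terminal alkynes with CO2 and organozinc reagents, here fed with an acyloxymethylzinc iodide as hydroxymethyl anion equivalent. The only ring closed in this step is the transient nickelacycle (oxidative cyclization of alkyne, CO2 and nickel); the butenolide ring is closed in step 12 by 5-exo-trig lactonization of the cis CH2OH and CO2H groups. No stereocentre is created and the silyloxy-bearing centre is not touched; the alkene geometry follows from the syn addition. The step needs regioselectivity (CO2 at the terminal carbon), which the branched α-silyloxy substituent should secure by sitting next to nickel and away from the forming C–C bond, and chemoselectivity for the alkyne over the four trisubstituted alkenes, which bind zerovalent nickel far more weakly; slow addition of 13 should suppress alkyne oligomerization.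

**Step 12**
Reactants: 15 the pivaloyloxymethyl acid from step 11
Product: 17 4-[(1R,3E,7E,11E)-1-(TBS-oxy)-4-[(TBS-oxy)methyl]-8,12,16-trimethylheptadeca-3,7,11,15-tetraen-1-yl]furan-2(5H)-one, via hydroxy acid 16 (not isolated)
Conditions: LiOH·H2O (5 equiv), THF/MeOH/H2O, 40 °C; then 1 M HCl to pH 3, rt
Reagents that add atoms: none
Why: saponification of the allylic pivalate frees a CH2OH group cis to the carboxyl, and on acidification this hydroxy acid should lactonize spontaneously (5-exo-trig) to the butenolide while both TBS ethers survive.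

**Step 13**
Reactants: 17 the bis-silylated butenolide from step 12
Product: 18 hippolide C, 4-[(1R,3E,7E,11E)-1-hydroxy-4-(hydroxymethyl)-8,12,16-trimethylheptadeca-3,7,11,15-tetraen-1-yl]furan-2(5H)-one
Conditions: HF·pyridine, pyridine/THF, 0 °C to rt
Reagents that add atoms: none
Why: buffered fluoride cleavage of both silyl ethers, which should leave the polyene, the allylic alcohol, the butenolide and the R carbinol centre unchanged.

**Compound list**
1 | 3-(trimethylsilyl)prop-2-ynal | C[Si](C)(C)C#CC=O | starting material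
2 | (3R)-1-(trimethylsilyl)hex-5-en-1-yn-3-ol | C=CC[C@@H](O)C#C[Si](C)(C)C | intermediate
3 | (3R)-3-(TBS-oxy)-1-(trimethylsilyl)hex-5-en-1-yne | C=CC[C@@H](O[Si](C)(C)C(C)(C)C)C#C[Si](C)(C)C | intermediate
4 | (3R)-3-(TBS-oxy)-5-(trimethylsilyl)pent-4-ynal | O=CC[C@@H](O[Si](C)(C)C(C)(C)C)C#C[Si](C)(C)C | intermediate
5 | ethyl (2Z,5R)-5-(TBS-oxy)-2-iodo-7-(trimethylsilyl)hept-2-en-6-ynoate | CCOC(=O)/C(I)=C/C[C@@H](O[Si](C)(C)C(C)(C)C)C#C[Si](C)(C)C | intermediate
6 | (2Z,5R)-5-(TBS-oxy)-2-iodo-7-(trimethylsilyl)hept-2-en-6-yn-1-ol | OC/C(I)=C/C[C@@H](O[Si](C)(C)C(C)(C)C)C#C[Si](C)(C)C | intermediate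
7 | (2Z,5R)-1,5-bis(TBS-oxy)-2-iodo-7-(trimethylsilyl)hept-2-en-6-yne | CC(C)(C)[Si](C)(C)OC/C(I)=C/C[C@@H](O[Si](C)(C)C(C)(C)C)C#C[Si](C)(C)C | intermediate
8 | (2E,6E)-farnesol | CC(C)=CCC/C(C)=C/CC/C(C)=C/CO | starting material
9 | (2E,6E)-farnesal | CC(C)=CCC/C(C)=C/CC/C(C)=C/C=O | intermediate
10 | (3E,7E)-4,8,12-trimethyltrideca-1,3,7,11-tetraene | CC(C)=CCC/C(C)=C/CC/C(C)=C/C=C | intermediate
11 | 9-[(3E,7E)-4,8,12-trimethyltrideca-3,7,11-trien-1-yl]-9-borabicyclo[3.3.1]nonane (B-homofarnesyl-9-BBN) | CC(C)=CCC/C(C)=C/CC/C(C)=C/CCB1C2CCCC1CCC2 | intermediate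
12 | (3R,5E,9E,13E)-3-(TBS-oxy)-6-[(TBS-oxy)methyl]-10,14,18-trimethyl-1-(trimethylsilyl)nonadeca-5,9,13,17-tetraen-1-yne | CC(C)=CCC/C(C)=C/CC/C(C)=C/CC/C(=C\C[C@@H](O[Si](C)(C)C(C)(C)C)C#C[Si](C)(C)C)CO[Si](C)(C)C(C)(C)C | intermediate
13 | (3R,5E,9E,13E)-3-(TBS-oxy)-6-[(TBS-oxy)methyl]-10,14,18-trimethylnonadeca-5,9,13,17-tetraen-1-yne | CC(C)=CCC/C(C)=C/CC/C(C)=C/CC/C(=C\C[C@@H](O[Si](C)(C)C(C)(C)C)C#C)CO[Si](C)(C)C(C)(C)C | intermediate
14 | oxanickelacyclopentenone from 13 and CO2, nickel on the substituted carbon (DBU ligands on nickel not written) | CC(C)=CCC/C(C)=C/CC/C(C)=C/CC/C(=C\C[C@@H](O[Si](C)(C)C(C)(C)C)C1=CC(=O)O[Ni]1)CO[Si](C)(C)C(C)(C)C | intermediate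
15 | (2E,4R,6E,10E,14E)-4-(TBS-oxy)-7-[(TBS-oxy)methyl]-11,15,19-trimethyl-3-[(pivaloyloxy)methyl]icosa-2,6,10,14,18-pentaenoic acid | CC(C)=CCC/C(C)=C/CC/C(C)=C/CC/C(=C\C[C@@H](O[Si](C)(C)C(C)(C)C)/C(COC(=O)C(C)(C)C)=C/C(=O)O)CO[Si](C)(C)C(C)(C)C | intermediate
16 | (2E,4R,6E,10E,14E)-4-(TBS-oxy)-7-[(TBS-oxy)methyl]-3-(hydroxymethyl)-11,15,19-trimethylicosa-2,6,10,14,18-pentaenoic acid | CC(C)=CCC/C(C)=C/CC/C(C)=C/CC/C(=C\C[C@@H](O[Si](C)(C)C(C)(C)C)/C(CO)=C/C(=O)O)CO[Si](C)(C)C(C)(C)C | intermediate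
17 | 4-[(1R,3E,7E,11E)-1-(TBS-oxy)-4-[(TBS-oxy)methyl]-8,12,16-trimethylheptadeca-3,7,11,15-tetraen-1-yl]furan-2(5H)-one | CC(C)=CCC/C(C)=C/CC/C(C)=C/CC/C(=C\C[C@@H](O[Si](C)(C)C(C)(C)C)C1=CC(=O)OC1)CO[Si](C)(C)C(C)(C)C | intermediate
18 | hippolide C | CC(C)=CCC/C(C)=C/CC/C(C)=C/CC/C(=C\C[C@@H](O)C1=CC(=O)OC1)CO | target

**Step count and risks**
Total step count: 13. Longest linear sequence: 11 steps (steps 1–6 and 9–13); steps 7–8 make the side-chain fragment.

Steps most likely to fail:

1. Step 11. The α-acyloxyalkylzinc may transmetalate to the nickelacycle too slowly, so that protonation to the simple acrylic acid or alkyne oligomerization takes over. Fallback, from 13 back to 17, making the two bonds one after the other: deprotonation of 13 (n-BuLi, THF, −78 °C) and trapping with methyl chloroformate would give the methyl ynoate F1. Anti-hydroiodination (NaI, AcOH, 70 °C) would give the (Z)-3-iodo enoate F2 with iodine cis to the ester. Stille coupling of F2 with (tributylstannyl)methanol (Pd(PPh3)4, dioxane, 80 °C) would install the hydroxymethyl group, which should lactonize onto the cis ester to give 17.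

2. Step 4. Iodine transfer to the ylide may be incomplete and the Z selectivity of the halo-olefination may erode, giving non-iodinated or E material that is hard to separate. Fallback, from 4 back to 6: Wittig reaction of 4 with (triphenylphosphoranylidene)acetaldehyde (toluene, 60 °C) would give the (2E,5R)-enal F3. α-Iodination by the addition–iodination–elimination sequence (I2, DMAP cat., K2CO3, THF/H2O) would give the (2Z,5R)-2-iodo enal F4. Luche reduction (NaBH4, CeCl3·7H2O, MeOH, −40 °C) would then give 6.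

3. Step 9. Transmetalation of the alkylborane may be slow, with competing protodeboronation, or the aqueous base may strip the alkynyl silane and let the free alkyne couple at palladium. Fallback with reversed polarity, from 10 and 7 back to 12: hydroboration–oxidation of 10 (9-BBN-H; NaOH, H2O2) would give (3E,7E)-homofarnesol F5, and I2, PPh3, imidazole would convert it into (3E,7E)-homofarnesyl iodide F6. Iodine–lithium exchange on 7 (t-BuLi, 2 equiv, Et2O, −78 °C) and addition of ZnBr2 would give the alkenylzinc bromide F7. Negishi coupling of F7 with F6 (tris(dibenzylideneacetone)dipalladium, tricyclopentylphosphine, N-methylimidazole, THF/NMP, 80 °C) would give 12.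

**Further compounds**
F1 | step 11 | methyl (4R,6E,10E,14E)-4-(TBS-oxy)-7-[(TBS-oxy)methyl]-11,15,19-trimethylicosa-6,10,14,18-tetraen-2-ynoate | CC(C)=CCC/C(C)=C/CC/C(C)=C/CC/C(=C\C[C@@H](O[Si](C)(C)C(C)(C)C)C#CC(=O)OC)CO[Si](C)(C)C(C)(C)C
F2 | step 11 | methyl (2Z,4R,6E,10E,14E)-4-(TBS-oxy)-7-[(TBS-oxy)methyl]-3-iodo-11,15,19-trimethylicosa-2,6,10,14,18-pentaenoate | CC(C)=CCC/C(C)=C/CC/C(C)=C/CC/C(=C\C[C@@H](O[Si](C)(C)C(C)(C)C)/C(I)=C/C(=O)OC)CO[Si](C)(C)C(C)(C)C
F3 | step 4 | (2E,5R)-5-(TBS-oxy)-7-(trimethylsilyl)hept-2-en-6-ynal | O=C/C=C/C[C@@H](O[Si](C)(C)C(C)(C)C)C#C[Si](C)(C)C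
F4 | step 4 | (2Z,5R)-5-(TBS-oxy)-2-iodo-7-(trimethylsilyl)hept-2-en-6-ynal | O=C/C(I)=C/C[C@@H](O[Si](C)(C)C(C)(C)C)C#C[Si](C)(C)C
F5 | step 9 | (3E,7E)-4,8,12-trimethyltrideca-3,7,11-trien-1-ol (homofarnesol) | CC(C)=CCC/C(C)=C/CC/C(C)=C/CCO
F6 | step 9 | (3E,7E)-1-iodo-4,8,12-trimethyltrideca-3,7,11-triene (homofarnesyl iodide) | CC(C)=CCC/C(C)=C/CC/C(C)=C/CCI
F7 | step 9 | alkenylzinc bromide from 7 (zinc in place of iodine) | CC(C)(C)[Si](C)(C)OC/C([Zn]Br)=C/C[C@@H](O[Si](C)(C)C(C)(C)C)C#C[Si](C)(C)C
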